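The ten-membered carbocycle C1–C10 has its C1 carbonyl directly across the ring from C6, with oxygenated C5 beside C6: it is a decalin (ring A C1–C6, ring B C1/C6–C10) whose shared C1–C6 bond is missing. The route builds that trans-decalin from a toluene-dihydrodiol-derived ring B ketone and a Roche-ester aldehyde by two aldol reactions, then cuts C1–C6 by Grob fragmentation. This one operation gives the ten-membered ring, the C1 ketone and the E C5=C6 alkene that later accepts O5 and O6. The precursor is a trans-fused C1 tertiary alcohol with an equatorial C5 mesylate, C3 as dioxolane and C13 already present as a tert-butyl acrylate.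

Key step: step 19

Remark: germacrane numbering (C1–C15; O-n is the oxygen on C-n) is used for all intermediates, the upper face of ring B is the face of the C10–O bond (O8 and O9 lie on the lower face), and the unisolated amines 24 and 25 are C11 epimer mixtures, which is immaterial because C11 becomes sp2.

Step 1
Reactants: 1 toluene cis-dihydrodiol
Product: 2 O8 mono-silyl ether
Conditions: TBSCl (1.05 equiv), imidazole, DMF, −20 °C
Reagents that add atoms: tert-butyldimethylsilyl chloride, CC(C)(C)[Si](C)(C)Cl
Why: Regioselective monosilylation of a cis-diol; the hydroxyl next to the unsubstituted alkene carbon (future O8) is less hindered than the one flanked by the methyl-bearing carbon and should react first with the bulky silyl chloride.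

Step 2
Reactants: 2 O8 mono-silyl ether
Product: 3 O8-silyl O9-MOM diene
Conditions: MOMCl, iPr2NEt, CH2Cl2, 0 °C to rt
Reagents that add atoms: chloromethyl methyl ether, COCCl
Why: Alkylation of the remaining allylic hydroxyl to the MOM ether under amine base, which generates no alkoxide and so should not cause silyl migration.

Step 3
Reactants: 3 O8-silyl O9-MOM diene
Product: 5 hydroxy enone, via endoperoxide 4 (not isolated)
Conditions: O2, hν (visible), tetraphenylporphyrin (cat.), CH2Cl2, −30 °C; then Et3N, 0 °C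
Reagents that add atoms: dioxygen, O=O
Why: Singlet-oxygen [4+2] cycloaddition on the face opposite the two ether groups sets the C10–O bond, and the Kornblum–DeLaMare rearrangement removes the only peroxide-bearing hydrogen (H-7) to give the C7 ketone and the tertiary C10 alcohol.

Step 4
Reactants: 5 hydroxy enone
Product: 6 bis-MOM enone
Conditions: MOMCl, iPr2NEt, Bu4NI (cat.), ClCH2CH2Cl, 50 °C
Reagents that add atoms: chloromethyl methyl ether, COCCl
Why: Iodide-assisted MOM ether formation on the tertiary alcohol, giving a C10 protecting group that cannot migrate to a neighbouring alkoxide later.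

Step 5
Reactants: 6 bis-MOM enone; 7 tert-butyl acetate
Product: 9 tertiary allylic alcohol, via lithium enolate 8 (not isolated)
Conditions: LiN(iPr)2, THF, −78 °C; then 6, −78 °C; AcOH
Reagents that add atoms: none
Why: Aldol-type 1,2-addition of a lithium ester enolate to the enone carbonyl at low temperature brings in C11 and C12; attack anti to the C8 silyl ether is expected, but the C7 configuration is erased in the next step.

Step 6
Reactants: 9 tertiary allylic alcohol
Product: 10 ring B enone
Conditions: [C5H5NH][CrO3Cl], NaOAc, 4 Å molecular sieves, CH2Cl2, rt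
Reagents that add atoms: pyridinium chlorochromate, [O-][Cr](=O)(=O)Cl.c1cc[nH+]cc1
Why: Dauben–Michno oxidative 1,3-transposition; the tertiary allylic chromate ester undergoes [3,3] shift to C1 and is oxidised to the C1 ketone with the C6=C7 alkene carrying the acetate arm.

Step 7
Reactants: 10 ring B enone
Product: 11 ring B ketone
Conditions: H2 (1 atm), 10% Pd/C, EtOAc, rt
Reagents that add atoms: none
Why: Heterogeneous hydrogenation of the enone should deliver hydrogen to the upper face, anti to the pseudoaxial C8 silyloxy group and the C10 methyl, placing the C7 acetate arm cis to O8.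

Step 8
Reactants: 12 Roche ester
Product: 13 hydroxy Weinreb amide
Conditions: MeNH(OMe)·HCl, iPrMgCl (3 equiv), THF, −20 °C
Reagents that add atoms: N,O-dimethylhydroxylamine hydrochloride, CNOC.Cl
Why: Aminolysis of the ester by the magnesium amide (Weinreb amide formation), conditions under which the C4 stereocentre is not expected to enolise.

Step 9
Reactants: 13 hydroxy Weinreb amide
Product: 14 hydroxy methyl ketone
Conditions: MeMgBr (2.5 equiv), THF, 0 °C; NH4Cl (aq)
Reagents that add atoms: methylmagnesium bromide, C[Mg]Br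
Why: Weinreb ketone synthesis; the chelated tetrahedral intermediate stops at the ketone and supplies C2 as the methyl group.

Step 10
Reactants: 14 hydroxy methyl ketone
Product: 16 ketal alcohol, via silyl ether 15 (not isolated)
Conditions: TMSOCH2CH2OTMS, TMSOTf (cat.), CH2Cl2, −78 to 0 °C; then K2CO3, MeOH
Reagents that add atoms: 1,2-bis(trimethylsilyloxy)ethane, C[Si](C)(C)OCCO[Si](C)(C)C
Why: Noyori ketalisation under aprotic low-temperature conditions avoids dehydration of the β-hydroxy ketone, and the silyl ether formed in passing is removed by methanolysis.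

Step 11
Reactants: 16 ketal alcohol
Product: 17 ketal aldehyde
Conditions: Dess–Martin periodinane, NaHCO3, CH2Cl2, 0 °C to rt
Reagents that add atoms: none
Why: Buffered Dess–Martin oxidation should give the α-branched aldehyde without epimerisation at C4; it is used at once.

Step 12
Reactants: 11 ring B ketone
Product: 18 enol silane
Conditions: TMSOTf, Et3N, CH2Cl2, 0 °C
Reagents that add atoms: trimethylsilyl trifluoromethanesulfonate, C[Si](C)(C)OS(=O)(=O)C(F)(F)F
Why: Soft enolisation gives the only possible enol silane (C1=C6), because C10 is quaternary and the ester is far less acidic.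

Step 13
Reactants: 18 enol silane; 17 ketal aldehyde
Product: 19 aldol adduct
Conditions: BF3·OEt2, CH2Cl2, −78 °C
Reagents that add atoms: none
Why: Mukaiyama aldol through an open transition state; Felkin–Anh attack on the aldehyde (ketal carbon as large group) sets C5 syn to the C4 methyl, and the enol silane reacts on the face anti to the C7 arm, which sets C6.

Step 14
Reactants: 19 aldol adduct
Product: 20 hydroxy diketone
Conditions: pyridinium p-toluenesulfonate (cat.), acetone/H2O 10:1, 45 °C
Reagents that add atoms: water, O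
Why: Mild acid-catalysed transketalisation to acetone unmasks the C3 methyl ketone while the silyl ether, the MOM ethers and the tert-butyl ester should survive.

Step 15
Reactants: 20 hydroxy diketone
Product: 21 trans-decalin ketol
Conditions: LiN(iPr)2 (2.3 equiv), THF, −78 to −40 °C; AcOH
Reagents that add atoms: none
Why: After deprotonation of the C5 hydroxyl, kinetic enolisation of the methyl ketone and intramolecular aldol addition of C2 to the C1 ketone (6-enolexo-exo-trig) close ring A; only the chair transition state leading to the trans-fused ketol keeps C4-Me and C5-O equatorial, so the C1 hydroxyl should end axial on the upper face.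

Step 16
Reactants: 21 trans-decalin ketol
Product: 23 diol ketal, via bis-silyl ether 22 (not isolated)
Conditions: TMSOCH2CH2OTMS (5 equiv), TMSOTf (cat.), CH2Cl2, −78 to −20 °C; pyridine; then K2CO3, MeOH, rt
Reagents that add atoms: 1,2-bis(trimethylsilyloxy)ethane, C[Si](C)(C)OCCO[Si](C)(C)C
Why: Noyori ketalisation converts the C3 ketone into the dioxolane at low temperature without acid-induced loss of the tertiary β-hydroxyl, and the trimethylsilyl ethers formed at O1 and O5 are cleaved by methanolysis.

Step 17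
Reactants: 23 diol ketal
Product: 26 acrylate diol, via Mannich base 24 (not isolated), via methiodide 25 (not isolated)
Conditions: LiN(iPr)2 (3.5 equiv), THF, −78 °C; [Me2N=CH2]I, −78 to 0 °C; H2O; then MeI, MeOH, rt; then NaHCO3 (aq), CH2Cl2
Reagents that add atoms: Eschenmoser's salt, C=[N+](C)C.[I-]
Why: Eschenmoser methylenation of the ester enolate (Mannich reaction, quaternisation, E1cB loss of trimethylamine) installs C13 at the one stage of the route that has no ketone.

Step 18
Reactants: 26 acrylate diol
Product: 27 C5 mesylate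
Conditions: MsCl, Et3N, CH2Cl2, −20 to 0 °C
Reagents that add atoms: methanesulfonyl chloride, CS(=O)(=O)Cl
Why: Sulfonylation through sulfene is selective for the secondary equatorial C5 hydroxyl; the tertiary C1 hydroxyl does not react.

Step 19
Reactants: 27 C5 mesylate
Product: 28 (E)-cyclodecenone
Conditions: KOtBu (1.1 equiv), THF, 0 °C; pH 7 buffer
Reagents that add atoms: none
Why: Deprotonation of the tertiary C1 hydroxyl gives an alkoxide whose lone pair pushes into the C1–C6 σ bond, which lies anti-periplanar to the equatorial C5–OMs bond, so that C1=O forms, C1–C6 breaks, C5=C6 forms and mesylate leaves in one concerted step; this is the Grob fragmentation of a cyclic 1,3-diol monosulfonate, the known route from trans-decalin substrates to (E)-cyclodec-5-enones. The ten-membered ring is not closed by bond formation: it appears when the bond shared by rings A and B is cleaved, a ring expansion by fragmentation. No sp3 stereocentre is created, and the E geometry should follow stereospecifically because in the trans-decalin the C4–C5 and C6–C7 bonds are anti-periplanar (equatorial C5–O, equatorial C6–C7). The step needs fragmentation to outrun oxetane closure of O1 onto C5, E2 elimination and attack on the acrylate or the product: the rigid trans-decalin fixes the required alignment, the equatorial mesylate has no anti-periplanar hydrogen, and the single equivalent of base ends as potassium mesylate, so that none remains for the β-keto ketal or the acrylate. C4, C7, C8, C9 and C10 are untouched.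

Step 20
Reactants: 28 (E)-cyclodecenone
Product: 29 5,6-diol
Conditions: OsO4 (5 mol%), N-methylmorpholine N-oxide (1.1 equiv), acetone/H2O, 0 °C; Na2SO3 (aq)
Reagents that add atoms: OsO4 (catalytic oxygen carrier), O=[Os](=O)(=O)=O; N-methylmorpholine N-oxide, C[N+]1([O-])CCOCC1; water, O
Why: Upjohn syn-dihydroxylation of the strained, electron-rich E alkene in preference to the electron-poor acrylate; only the outer face of the trans-cycloalkene is open, and in the conformer inherited from the decalin (H-4 and H-7 eclipsing the alkene, C1–C3 and C8–C10 beneath it) that face should give the 5S,6S diol.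

Step 21
Reactants: 29 5,6-diol
Product: 30 5,6-acetonide
Conditions: 2-methoxypropene, pyridinium p-toluenesulfonate (cat.), CH2Cl2, 0 °C
Reagents that add atoms: 2-methoxypropene, COC(C)=C
Why: Kinetic acid-catalysed acetonide formation masks both new hydroxyls; the threo diol gives a trans-disubstituted dioxolane.

Step 22
Reactants: 30 5,6-acetonide
Product: 31 C8 alcohol
Conditions: Bu4NF, AcOH (1:1), THF, rt
Reagents that add atoms: none
Why: Buffered fluoride desilylation frees O8 alone; acetic acid suppresses alkoxide formation and hence lactonisation onto the tert-butyl ester and opening of the β-keto ketal.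

Step 23
Reactants: 31 C8 alcohol; 32 angelic acid
Product: 34 C8 angelate, via mixed anhydride 33 (not isolated)
Conditions: 2,4,6-trichlorobenzoyl chloride, Et3N, toluene, rt; then 31, toluene, 75 °C
Reagents that add atoms: none
Why: Yamaguchi-type esterification through the pre-formed mixed anhydride without a nucleophilic pyridine catalyst, conditions chosen to keep the Z geometry of the angelate; O8 is the only free hydroxyl.

Step 24
Reactants: 34 C8 angelate
Product: 36 target, via seco acid 35 (not isolated)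
Conditions: CF3CO2H/H2O 9:1, CH2Cl2, 0 °C to rt
Reagents that add atoms: none
Why: Aqueous acid removes both MOM ethers, both ketals and the tert-butyl group; the C12 acid should then lactonise onto O6 (γ, O8 being acylated) and the α'-hydroxy 1,3-diketone should cyclodehydrate through O10 and C3 to the 3(2H)-furanone, a five-ring closure that is usually fast under mild acid.

Compound list
1 | (1S,2R)-3-methylcyclohexa-3,5-diene-1,2-diol (toluene cis-dihydrodiol) | CC1=CC=C[C@H](O)[C@@H]1O | starting material
2 | (1R,6S)-6-[(tert-butyldimethylsilyl)oxy]-2-methylcyclohexa-2,4-dien-1-ol (O8 silylated, O9 free) | CC1=CC=C[C@H](O[Si](C)(C)C(C)(C)C)[C@@H]1O | intermediate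
3 | tert-butyl{[(1S,6R)-6-(methoxymethoxy)-5-methylcyclohexa-2,4-dien-1-yl]oxy}dimethylsilane | CC1=CC=C[C@H](O[Si](C)(C)C(C)(C)C)[C@@H]1OCOC | intermediate
4 | 8-[(tert-butyldimethylsilyl)oxy]-7-(methoxymethoxy)-1-methyl-2,3-dioxabicyclo[2.2.2]oct-5-ene, peroxide bridge on the face opposite both ethers | O1O[C@@]2(C)C=C[C@@H]1[C@H](O[Si](C)(C)C(C)(C)C)[C@@H]2OCOC | intermediate (not isolated)
5 | (4S,5S,6R)-6-[(tert-butyldimethylsilyl)oxy]-4-hydroxy-5-(methoxymethoxy)-4-methylcyclohex-2-en-1-one (C7 ketone, C10 tertiary alcohol) | O=C1C=C[C@](C)(O)[C@@H](OCOC)[C@H]1O[Si](C)(C)C(C)(C)C | intermediate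
6 | (4S,5S,6R)-6-[(tert-butyldimethylsilyl)oxy]-4,5-bis(methoxymethoxy)-4-methylcyclohex-2-en-1-one | O=C1C=C[C@](C)(OCOC)[C@@H](OCOC)[C@H]1O[Si](C)(C)C(C)(C)C | intermediate
7 | tert-butyl acetate | CC(=O)OC(C)(C)C | starting material
8 | lithium enolate of tert-butyl acetate | C=C(O[Li])OC(C)(C)C | intermediate (not isolated)
9 | tert-butyl 2-[6-(tert-butyldimethylsilyloxy)-1-hydroxy-4,5-bis(methoxymethoxy)-4-methylcyclohex-2-en-1-yl]acetate; C8, C9, C10 as in 6, acetate arm on the upper face at the C7 carbinol | CC(C)(C)OC(=O)C[C@]1(O)C=C[C@](C)(OCOC)[C@@H](OCOC)[C@H]1O[Si](C)(C)C(C)(C)C | intermediate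
10 | tert-butyl 2-[6-(tert-butyldimethylsilyloxy)-4,5-bis(methoxymethoxy)-4-methyl-3-oxocyclohex-1-en-1-yl]acetate (C1 ketone, C6=C7; C8, C9, C10 as in 6) | CC(C)(C)OC(=O)CC1=CC(=O)[C@](C)(OCOC)[C@@H](OCOC)[C@H]1O[Si](C)(C)C(C)(C)C | intermediate
11 | tert-butyl 2-[(1R,2S,3S,4R)-2-[(tert-butyldimethylsilyl)oxy]-3,4-bis(methoxymethoxy)-4-methyl-5-oxocyclohexyl]acetate (ring B ketone; H-7 on the upper face, arm cis to O8 and O9) | CC(C)(C)OC(=O)C[C@H]1CC(=O)[C@](C)(OCOC)[C@@H](OCOC)[C@H]1O[Si](C)(C)C(C)(C)C | intermediate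
12 | methyl (S)-3-hydroxy-2-methylpropanoate (Roche ester) | COC(=O)[C@@H](C)CO | starting material
13 | (S)-3-hydroxy-N-methoxy-N,2-dimethylpropanamide | CON(C)C(=O)[C@@H](C)CO | intermediate
14 | (S)-4-hydroxy-3-methylbutan-2-one | CC(=O)[C@@H](C)CO | intermediate
15 | trimethyl[(S)-2-(2-methyl-1,3-dioxolan-2-yl)propoxy]silane | CC1(OCCO1)[C@@H](C)CO[Si](C)(C)C | intermediate (not isolated)
16 | (S)-2-(2-methyl-1,3-dioxolan-2-yl)propan-1-ol | CC1(OCCO1)[C@@H](C)CO | intermediate
17 | (S)-2-(2-methyl-1,3-dioxolan-2-yl)propanal (C5 aldehyde, C4 methyl, C3 ketal, C2 methyl) | CC1(OCCO1)[C@@H](C)C=O | intermediate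
18 | trimethylsilyl enol ether of 11 (C1–OSiMe3, C1=C6) | CC(C)(C)OC(=O)C[C@H]1C=C(O[Si](C)(C)C)[C@](C)(OCOC)[C@@H](OCOC)[C@H]1O[Si](C)(C)C(C)(C)C | intermediate
19 | aldol adduct: ring B ketone 11 carrying at C6, trans to the C7 arm, the (1S,2S)-1-hydroxy-2-(2-methyl-1,3-dioxolan-2-yl)propyl group (5,6-syn, 4,5-syn) | C[C@H](C1(C)OCCO1)[C@H](O)[C@H]2[C@H](CC(=O)OC(C)(C)C)[C@H](O[Si](C)(C)C(C)(C)C)[C@H](OCOC)[C@@](C)(OCOC)C2=O | intermediate
20 | hydroxy diketone: as 19 with the dioxolane replaced by the C3 methyl ketone | C[C@H](C(C)=O)[C@H](O)[C@H]1[C@H](CC(=O)OC(C)(C)C)[C@H](O[Si](C)(C)C(C)(C)C)[C@H](OCOC)[C@@](C)(OCOC)C1=O | intermediate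
21 | trans-decalin ketol: C1 tertiary OH axial on the upper face, H-6 axial on the lower face, 5-OH and 4-Me equatorial, C3 ketone; ring B as in 11 | C[C@H]1[C@H](O)[C@H]2[C@H](CC(=O)OC(C)(C)C)[C@H](O[Si](C)(C)C(C)(C)C)[C@H](OCOC)[C@@](C)(OCOC)[C@]2(O)CC1=O | intermediate
22 | C3 ethylene ketal of 21 with O1 and O5 as trimethylsilyl ethers | C[C@H]1[C@H](O[Si](C)(C)C)[C@H]2[C@H](CC(=O)OC(C)(C)C)[C@H](O[Si](C)(C)C(C)(C)C)[C@H](OCOC)[C@@](C)(OCOC)[C@]2(O[Si](C)(C)C)CC13OCCO3 | intermediate (not isolated)
23 | trans-decalin diol ketal: C3 dioxolane, C1–OH, C5–OH, C7 arm CH2CO2tBu | C[C@H]1[C@H](O)[C@H]2[C@H](CC(=O)OC(C)(C)C)[C@H](O[Si](C)(C)C(C)(C)C)[C@H](OCOC)[C@@](C)(OCOC)[C@]2(O)CC13OCCO3 | intermediate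
24 | Mannich base: 23 with CH2NMe2 on C11 (C11 epimers) | C[C@H]1[C@H](O)[C@H]2[C@H](C(CN(C)C)C(=O)OC(C)(C)C)[C@H](O[Si](C)(C)C(C)(C)C)[C@H](OCOC)[C@@](C)(OCOC)[C@]2(O)CC13OCCO3 | intermediate (not isolated)
25 | methiodide of 24 (C11 epimers) | C[C@H]1[C@H](O)[C@H]2[C@H](C(C[N+](C)(C)C)C(=O)OC(C)(C)C)[C@H](O[Si](C)(C)C(C)(C)C)[C@H](OCOC)[C@@](C)(OCOC)[C@]2(O)CC13OCCO3.[I-] | intermediate (not isolated)
26 | trans-decalin diol ketal with the C7 arm as tert-butyl acrylate (C11=C13) | C[C@H]1[C@H](O)[C@H]2[C@H](C(=C)C(=O)OC(C)(C)C)[C@H](O[Si](C)(C)C(C)(C)C)[C@H](OCOC)[C@@](C)(OCOC)[C@]2(O)CC13OCCO3 | intermediate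
27 | fragmentation precursor: trans-decalin with C1–OH (axial), C3 dioxolane, equatorial C5 mesylate, 4-Me equatorial, 8-OTBS, 9-OMOM, 10-OMOM, C7 tert-butyl acrylate | C[C@H]1[C@H](OS(C)(=O)=O)[C@H]2[C@H](C(=C)C(=O)OC(C)(C)C)[C@H](O[Si](C)(C)C(C)(C)C)[C@H](OCOC)[C@@](C)(OCOC)[C@]2(O)CC13OCCO3 | intermediate
28 | (E)-cyclodec-5-enone: C1 ketone, C3 dioxolane, E C5=C6, 8-OTBS, 9-OMOM, 10-OMOM, C7 tert-butyl acrylate | C[C@H]1/C=C/[C@H](C(=C)C(=O)OC(C)(C)C)[C@H](O[Si](C)(C)C(C)(C)C)[C@H](OCOC)[C@@](C)(OCOC)C(=O)CC13OCCO3 | intermediate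
29 | 5,6-diol of 28 (5S,6S in target numbering) | C[C@H]1[C@H](O)[C@@H](O)[C@H](C(=C)C(=O)OC(C)(C)C)[C@H](O[Si](C)(C)C(C)(C)C)[C@H](OCOC)[C@@](C)(OCOC)C(=O)CC13OCCO3 | intermediate
30 | 5,6-O-isopropylidene derivative of 29 | C[C@H]1[C@@H]2OC(C)(C)O[C@H]2[C@H](C(=C)C(=O)OC(C)(C)C)[C@H](O[Si](C)(C)C(C)(C)C)[C@H](OCOC)[C@@](C)(OCOC)C(=O)CC13OCCO3 | intermediate
31 | C8 alcohol: 30 without the silyl group | C[C@H]1[C@@H]2OC(C)(C)O[C@H]2[C@H](C(=C)C(=O)OC(C)(C)C)[C@H](O)[C@H](OCOC)[C@@](C)(OCOC)C(=O)CC13OCCO3 | intermediate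
32 | angelic acid, (Z)-2-methylbut-2-enoic acid | C/C=C(/C)C(=O)O | starting material
33 | (Z)-2-methylbut-2-enoic 2,4,6-trichlorobenzoic anhydride | C/C=C(/C)C(=O)OC(=O)c1c(Cl)cc(Cl)cc1Cl | intermediate (not isolated)
34 | C8 angelate of 31 | C[C@H]1[C@@H]2OC(C)(C)O[C@H]2[C@H](C(=C)C(=O)OC(C)(C)C)[C@H](OC(=O)/C(C)=C\C)[C@H](OCOC)[C@@](C)(OCOC)C(=O)CC13OCCO3 | intermediate
35 | seco acid: 1,3-diketone with free 5-, 6-, 9-, 10-OH, 8-angelate and the C11(=C13)–C12 acrylic acid | C[C@H]1[C@H](O)[C@@H](O)[C@H](C(=C)C(=O)O)[C@H](OC(=O)/C(C)=C\C)[C@H](O)[C@@](C)(O)C(=O)CC1=O | intermediate (not isolated)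
36 | CNP0206920.2: (4S,5S,6S,7S,8S,9S,10R)-8-[(Z)-2-methylbut-2-enoyloxy]-5,9-dihydroxy-1-oxo-3,10-epoxygermacra-2,11(13)-dien-12,6-olide | C=C1C(=O)O[C@@H]2[C@@H](O)[C@H](C)C3=CC(=O)[C@](C)(O3)[C@@H](O)[C@@H](OC(=O)/C(C)=C\C)[C@@H]12 | target

Total step count: 24. Longest linear sequence: 20 steps (steps 1–7, then 12–24); the aldehyde branch (steps 8–11) joins at step 13.

Steps most likely to fail

Step 19 (fragmentation). What may go wrong: tert-butoxide or the product enolate adds to the acrylate, or the acrylate isomerises, faster than the alkoxide fragments. The fallback carries C13 through the fragmentation in masked form. It sets out from 24, which is isolated after the Mannich stage of step 17 instead of being quaternised. Mesylation (MsCl, Et3N, CH2Cl2) should give the amino mesylate F1, and KOtBu in THF at 0 °C the amino cyclodecenone F2. MeI then gives the methiodide F3, and NaHCO3 eliminates trimethylamine; the route is rejoined at 28.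

Step 20 (dihydroxylation). What may go wrong: poor facial selectivity, because the ten-membered ring populates a second conformer and the osmium reagent adds to the other face of the alkene. The fallback is a Woodward cis-hydroxylation, which puts both oxygens on the face opposite to the one first attacked by the electrophile. It sets out from 28. I2 and AgOAc in AcOH should give the iodo acetate F4 (iodonium on the exposed face, acetate anti at C6). Water then opens the acetoxonium ion formed by displacement of iodide to the hydroxy acetate F5, and K2CO3 in MeOH at 0 °C returns the route to 29.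

Step 13 (aldol). What may go wrong: poor facial selectivity at the aldehyde, so that the C5 hydroxyl ends on the wrong side (axial after ring closure), where it cannot fragment. The fallback sets C5 by hydroxyl-directed reduction instead. It sets out at the stage of 23, from the C5-epimeric material carried through steps 14–16, 5-epi-23 F6. Dess–Martin oxidation of the secondary hydroxyl should give the C5 ketone F7, in which C4 and C6 can settle in their equatorial arrangement. Me4NBH(OAc)3 in AcOH/MeCN at −20 °C (Evans–Saksena reduction, hydride delivered from the axial C1 hydroxyl) should then give the 1,3-anti diol with the equatorial C5 hydroxyl, which is 23.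

Further compounds
F1 | step 19 | C5 mesylate of Mannich base 24 (C11 epimers) | C[C@H]1[C@H](OS(C)(=O)=O)[C@H]2[C@H](C(CN(C)C)C(=O)OC(C)(C)C)[C@H](O[Si](C)(C)C(C)(C)C)[C@H](OCOC)[C@@](C)(OCOC)[C@]2(O)CC13OCCO3
F2 | step 19 | (E)-cyclodecenone with the C7 arm as the dimethylaminomethyl ester (C11 epimers) | C[C@H]1/C=C/[C@H](C(CN(C)C)C(=O)OC(C)(C)C)[C@H](O[Si](C)(C)C(C)(C)C)[C@H](OCOC)[C@@](C)(OCOC)C(=O)CC13OCCO3
F3 | step 19 | methiodide of F2 | C[C@H]1/C=C/[C@H](C(C[N+](C)(C)C)C(=O)OC(C)(C)C)[C@H](O[Si](C)(C)C(C)(C)C)[C@H](OCOC)[C@@](C)(OCOC)C(=O)CC13OCCO3.[I-]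
F4 | step 20 | 5-iodo 6-acetate of 28 | C[C@H]1[C@@H](I)[C@@H](OC(C)=O)[C@H](C(=C)C(=O)OC(C)(C)C)[C@H](O[Si](C)(C)C(C)(C)C)[C@H](OCOC)[C@@](C)(OCOC)C(=O)CC13OCCO3
F5 | step 20 | 6-O-acetate of diol 29 | C[C@H]1[C@H](O)[C@@H](OC(C)=O)[C@H](C(=C)C(=O)OC(C)(C)C)[C@H](O[Si](C)(C)C(C)(C)C)[C@H](OCOC)[C@@](C)(OCOC)C(=O)CC13OCCO3
F6 | step 13 | 5-epi-23 (axial C5 hydroxyl) | C[C@H]1[C@@H](O)[C@H]2[C@H](CC(=O)OC(C)(C)C)[C@H](O[Si](C)(C)C(C)(C)C)[C@H](OCOC)[C@@](C)(OCOC)[C@]2(O)CC13OCCO3
F7 | step 13 | C5 ketone of 23 | C[C@H]1C(=O)[C@H]2[C@H](CC(=O)OC(C)(C)C)[C@H](O[Si](C)(C)C(C)(C)C)[C@H](OCOC)[C@@](C)(OCOC)[C@]2(O)CC13OCCO3
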